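**Strategy.** Everything rests on disconnecting the C3–O bond: the cis C3 acetate and the acrolein are both read as an opened cis-fused α-methylene-γ-butyrolactone bridging C2 and C3 of the dihydrofuran ring B. One anodic oxidation of an acrylic acid removes the benzylic C3–H, whose carbon is bonded to C3a, ortho to the O1-bearing C7a of benzene ring A, while the carboxyl group on Cα, anchored at C2, captures C3 from its own face; this closes the lactone and fixes C3 relative to C2. The precursor is the (2R)-2-(2,3-dihydrobenzofuran-2-yl)acrylic acid already carrying the (R)-angelate side chain at C5, assembled by Morita–Baylis–Hillman chemistry and an enantioconvergent allylic etherification.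

Key step: step 12

Assumption: in step 8 the pseudoenantiomer of the catalyst, quinidine-derived (DHQD)2PHAL or quinine-derived (DHQ)2PHAL, is chosen so that the (2R) ether is formed.

Note: C2 is labelled (R) up to 18 and (S) from 19 on only because C3 gains CIP priority when it receives oxygen; its geometry never changes.

**Step 1**
Reactants: 1 4'-hydroxyacetophenone; 2 allyl bromide
Product: 3 4'-(allyloxy)acetophenone
Conditions: K2CO3, acetone, reflux
Reagents that add atoms: none
Why: Williamson ether synthesis, in which the phenoxide formed by K2CO3 is alkylated at oxygen by the primary allylic bromide in an SN2 reaction.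

**Step 2**
Reactants: 3 4'-(allyloxy)acetophenone
Product: 5 3'-allyl-4'-hydroxyacetophenone, via Claisen dienone 4 (not isolated)
Conditions: N,N-diethylaniline, 200 °C
Reagents that add atoms: none
Why: Aromatic Claisen rearrangement, in which the [3,3]-sigmatropic shift delivers the allyl group to the free ortho carbon as dienone 4, which tautomerises to the phenol.

**Step 3**
Reactants: 5 3'-allyl-4'-hydroxyacetophenone
Product: 6 3'-allyl-4'-(triisopropylsilyloxy)acetophenone
Conditions: iPr3SiCl, imidazole, DMF, rt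
Reagents that add atoms: triisopropylsilyl chloride, CC(C)[Si](Cl)(C(C)C)C(C)C
Why: Silylation of a phenol with a silyl chloride and imidazole; the phenol must be masked because it would otherwise be acylated before the secondary alcohol in step 6, and the bulky silyl ether withstands DABCO and DMAP.

**Step 4**
Reactants: 6 3'-allyl-4'-(triisopropylsilyloxy)acetophenone
Product: 8 [5-acetyl-2-(triisopropylsilyloxy)phenyl]acetaldehyde, via secondary ozonide 7 (not isolated)
Conditions: O3, CH2Cl2, −78 °C; then PPh3, −78 °C to rt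
Reagents that add atoms: ozone, [O-][O+]=O
Why: Ozonolysis of the terminal alkene with reductive cleavage of ozonide 7 by PPh3 should give the arylacetaldehyde, the acetyl-deactivated arene being inert to ozone at −78 °C; the enolisable aldehyde is used at once.

**Step 5**
Reactants: 8 [5-acetyl-2-(triisopropylsilyloxy)phenyl]acetaldehyde; 9 methyl acrylate
Product: 10 methyl 4-[5-acetyl-2-(triisopropylsilyloxy)phenyl]-3-hydroxy-2-methylidenebutanoate (racemic)
Conditions: DABCO (1 equiv), methyl acrylate (5 equiv, neat), rt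
Reagents that add atoms: none
Why: Morita–Baylis–Hillman reaction, in which the ammonium enolate from DABCO and the acrylate attacks the aldehyde while the aryl ketone is too unreactive to compete; the carbinol centre is formed racemic on purpose because step 8 is enantioconvergent.

**Step 6**
Reactants: 10 methyl 4-[5-acetyl-2-(triisopropylsilyloxy)phenyl]-3-hydroxy-2-methylidenebutanoate
Product: 11 methyl 4-[5-acetyl-2-(triisopropylsilyloxy)phenyl]-3-[(tert-butoxycarbonyl)oxy]-2-methylidenebutanoate (racemic)
Conditions: Boc2O, DMAP (cat.), CH2Cl2, 0 °C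
Reagents that add atoms: di-tert-butyl dicarbonate, CC(C)(C)OC(=O)OC(=O)OC(C)(C)C
Why: DMAP-catalysed acylation of the secondary allylic alcohol installs the carbonate leaving group needed for Lewis-base ionisation; the centre stays racemic.

**Step 7**
Reactants: 11 the tert-butyl carbonate of 10
Product: 12 methyl 4-(5-acetyl-2-hydroxyphenyl)-3-[(tert-butoxycarbonyl)oxy]-2-methylidenebutanoate (racemic)
Conditions: Bu4NF, AcOH, THF, 0 °C
Reagents that add atoms: none
Why: Fluoride cleavage of the aryl silyl ether, fast for an electron-poor phenol; acetic acid keeps the liberated phenol protonated so that it does not attack the allylic carbonate before the chiral catalyst is present.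

**Step 8**
Reactants: 12 methyl 4-(5-acetyl-2-hydroxyphenyl)-3-[(tert-butoxycarbonyl)oxy]-2-methylidenebutanoate
Product: 13 methyl 2-[(2R)-5-acetyl-2,3-dihydro-1-benzofuran-2-yl]prop-2-enoate
Conditions: (DHQD)2PHAL or (DHQ)2PHAL (10 mol%; the pseudoenantiomer that furnishes the (2R) ether), toluene, 0 °C to rt
Reagents that add atoms: none
Why: Tertiary-amine-catalysed allylic substitution of a Morita–Baylis–Hillman carbonate (SN2' then SN2'), in which the quinuclidine nitrogen adds to the CH2 terminus and expels tert-butyl carbonate so that both enantiomers of 12 give the same allylammonium ion, the released tert-butoxide deprotonates the phenol, and the phenoxide closes ring B at the γ-carbon in a 5-exo closure on the face left open by the alkaloid, which sets C2 as (R).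

**Step 9**
Reactants: 13 methyl 2-[(2R)-5-acetyl-2,3-dihydro-1-benzofuran-2-yl]prop-2-enoate
Product: 14 methyl 2-[(2R)-5-[(1R)-1-hydroxyethyl]-2,3-dihydro-1-benzofuran-2-yl]prop-2-enoate
Conditions: RuCl[(R,R)-TsDPEN](p-cymene) (1 mol%), HCO2H–Et3N (5:2), CH2Cl2, rt
Reagents that add atoms: none
Why: Noyori asymmetric transfer hydrogenation, in which the (R,R)-TsDPEN ruthenium hydride delivers hydride to one face of the aryl methyl ketone through the six-membered bifunctional transition state and should give the (R)-carbinol as with acetophenone, under catalyst control that is independent of the remote C2 centre and leaves the acrylate untouched.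

**Step 10**
Reactants: 14 methyl 2-[(2R)-5-[(1R)-1-hydroxyethyl]-2,3-dihydro-1-benzofuran-2-yl]prop-2-enoate; 15 angelic acid
Product: 17 methyl 2-[(2R)-5-[(1R)-1-(angeloyloxy)ethyl]-2,3-dihydro-1-benzofuran-2-yl]prop-2-enoate, via angelic 2,4,6-trichlorobenzoic anhydride 16 (not isolated)
Conditions: 15, 2,4,6-Cl3C6H2COCl, Et3N, toluene, rt; then 14, 60 °C
Reagents that add atoms: none
Why: Yamaguchi-type esterification through mixed anhydride 16 without DMAP, the established way to acylate with angelic acid without Z to E isomerisation to the tiglate; the carbinol C–O bond is not broken, so the (R) centre is retained.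

**Step 11**
Reactants: 17 methyl 2-[(2R)-5-[(1R)-1-(angeloyloxy)ethyl]-2,3-dihydro-1-benzofuran-2-yl]prop-2-enoate
Product: 18 2-[(2R)-5-[(1R)-1-(angeloyloxy)ethyl]-2,3-dihydro-1-benzofuran-2-yl]prop-2-enoic acid
Conditions: Me3SnOH, ClCH2CH2Cl, 70 °C; then cold 0.5 M HCl
Reagents that add atoms: trimethyltin hydroxide, C[Sn](C)(C)O
Why: Me3SnOH-mediated hydrolysis of a methyl ester under neutral conditions, in which the unhindered methyl ester reacts while the hindered secondary angelate survives and no free base is present to isomerise the angelate or open ring B.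

**Step 12**
Reactants: 18 2-[(2R)-5-[(1R)-1-(angeloyloxy)ethyl]-2,3-dihydro-1-benzofuran-2-yl]prop-2-enoic acid
Product: 19 (1R)-1-[(3aS,8bS)-3-methylidene-2-oxo-2,3,3a,8b-tetrahydrofuro[3,2-b][1]benzofuran-7-yl]ethyl (2Z)-2-methylbut-2-enoate
Conditions: graphite anode, Pt cathode, undivided cell, constant current (2 mA cm−2, 2.2 F mol−1), Bu4NBF4 (0.1 M), 2,6-lutidine (2 equiv), (CF3)2CHOH–CH2Cl2 (1:4), −20 °C
Reagents that add atoms: none
Why: Proposed new method: anodic oxidation of the alkyl aryl ether (ring A) gives its radical cation, the carboxylate on Cα (kept ionised by 2,6-lutidine) takes the C3 proton that faces it, and a second electron transfer gives a benzylic C3 cation stabilised through C3a–C7a by O1, which the same carboxylate captures; the closest known reaction type is the anodic or quinone-mediated dehydrogenative lactonisation of carboxylic acids at benzylic C–H bonds of electron-rich arenes, which has not been shown at C3 of a 2,3-dihydrobenzofuran. The lactone (ring C) closes in a 5-exo-trig mode on the planar cation. The new C3 centre is controlled by the existing C2 centre, since a 5/5 fusion can only be cis and the tethered oxygen can reach C3 only on the face of the C2 substituent. Site selectivity for C3–H over the para side-chain C–H is needed and is secured by the internal carboxylate base, which reaches only C3, by the better overlap of the ring C3–H bonds with the arene and by the electron-withdrawing acyloxy group on the side-chain carbon. Capture must also outrun loss of the C2 proton (aromatisation to the benzofuran) and ionisation of the two benzylic esters, which the pre-organised nucleophile, the lutidine buffer, the small share of (CF3)2CHOH and the low temperature favour. Proton reduction to H2 at the cathode balances the cell.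

**Step 13**
Reactants: 19 the cis-fused methylidene lactone
Product: 20 (1R)-1-[(2S,3S)-3-hydroxy-2-{3-[methoxy(methyl)amino]-3-oxoprop-1-en-2-yl}-2,3-dihydro-1-benzofuran-5-yl]ethyl (2Z)-2-methylbut-2-enoate
Conditions: AlMe3, MeNHOMe·HCl, CH2Cl2, 0 °C; then 19, 0 °C; aq. potassium sodium tartrate
Reagents that add atoms: N,O-dimethylhydroxylamine hydrochloride, CNOC.Cl
Why: Weinreb aminolysis of a lactone with an aluminium amide, in which the strained lactone carbonyl with its benzylic alkoxide leaving group reacts at 0 °C while the hindered conjugated angelate does not, and only the acyl C–O bond breaks so that the cis C3 oxygen is kept; the crude hydroxy amide is acetylated at once so that it cannot close back to 19.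

**Step 14**
Reactants: 20 the hydroxy N-methoxy-N-methylamide
Product: 21 (1R)-1-[(2S,3S)-3-acetoxy-2-{3-[methoxy(methyl)amino]-3-oxoprop-1-en-2-yl}-2,3-dihydro-1-benzofuran-5-yl]ethyl (2Z)-2-methylbut-2-enoate
Conditions: Ac2O, pyridine, DMAP (cat.), CH2Cl2, 0 °C
Reagents that add atoms: acetic anhydride, CC(=O)OC(C)=O
Why: DMAP-catalysed acetylation of the secondary benzylic alcohol, kept short and cold to avoid elimination across C2–C3; no stereocentre is touched.

**Step 15**
Reactants: 21 the acetoxy N-methoxy-N-methylamide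
Product: 22 (1R)-1-[(2S,3S)-3-acetoxy-2-(3-oxoprop-1-en-2-yl)-2,3-dihydro-1-benzofuran-5-yl]ethyl (2Z)-2-methylbut-2-enoate (CNP0294391.4)
Conditions: Cp2Zr(H)Cl (1.5 equiv), THF, rt; then H2O, silica gel
Reagents that add atoms: none
Why: Reduction of a tertiary N-methoxy-N-methylamide to the aldehyde with Cp2Zr(H)Cl, in which addition of Zr–H to the amide carbonyl gives a stable zirconium hemiaminal that releases the aldehyde only on work-up, while the acetate and angelate esters are not reduced by this reagent.

**Compound list**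

1 | 4'-hydroxyacetophenone | CC(=O)c1ccc(O)cc1 | starting material
2 | allyl bromide | C=CCBr | starting material
3 | 4'-(allyloxy)acetophenone | CC(=O)c1ccc(OCC=C)cc1 | intermediate
4 | 4-acetyl-6-allylcyclohexa-2,4-dien-1-one (Claisen dienone, racemic) | CC(=O)C1=CC(CC=C)C(=O)C=C1 | intermediate (not isolated)
5 | 3'-allyl-4'-hydroxyacetophenone | CC(=O)c1ccc(O)c(CC=C)c1 | intermediate
6 | 3'-allyl-4'-(triisopropylsilyloxy)acetophenone | CC(=O)c1ccc(O[Si](C(C)C)(C(C)C)C(C)C)c(CC=C)c1 | intermediate
7 | 1-[3-(1,2,4-trioxolan-3-ylmethyl)-4-(triisopropylsilyloxy)phenyl]ethanone (secondary ozonide, racemic) | CC(=O)c1ccc(O[Si](C(C)C)(C(C)C)C(C)C)c(CC2OCOO2)c1 | intermediate (not isolated)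
8 | [5-acetyl-2-(triisopropylsilyloxy)phenyl]acetaldehyde | CC(=O)c1ccc(O[Si](C(C)C)(C(C)C)C(C)C)c(CC=O)c1 | intermediate
9 | methyl acrylate | C=CC(=O)OC | starting material
10 | methyl 4-[5-acetyl-2-(triisopropylsilyloxy)phenyl]-3-hydroxy-2-methylidenebutanoate (racemic) | C=C(C(=O)OC)C(O)Cc1cc(C(C)=O)ccc1O[Si](C(C)C)(C(C)C)C(C)C | intermediate
11 | methyl 4-[5-acetyl-2-(triisopropylsilyloxy)phenyl]-3-[(tert-butoxycarbonyl)oxy]-2-methylidenebutanoate (racemic) | C=C(C(=O)OC)C(OC(=O)OC(C)(C)C)Cc1cc(C(C)=O)ccc1O[Si](C(C)C)(C(C)C)C(C)C | intermediate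
12 | methyl 4-(5-acetyl-2-hydroxyphenyl)-3-[(tert-butoxycarbonyl)oxy]-2-methylidenebutanoate (racemic) | C=C(C(=O)OC)C(OC(=O)OC(C)(C)C)Cc1cc(C(C)=O)ccc1O | intermediate
13 | methyl 2-[(2R)-5-acetyl-2,3-dihydro-1-benzofuran-2-yl]prop-2-enoate | C=C(C(=O)OC)[C@@H]1Oc2ccc(C(C)=O)cc2C1 | intermediate
14 | methyl 2-[(2R)-5-[(1R)-1-hydroxyethyl]-2,3-dihydro-1-benzofuran-2-yl]prop-2-enoate | C=C(C(=O)OC)[C@@H]1Oc2ccc([C@@H](C)O)cc2C1 | intermediate
15 | angelic acid, (2Z)-2-methylbut-2-enoic acid | C/C=C(/C)C(=O)O | starting material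
16 | (2Z)-2-methylbut-2-enoic 2,4,6-trichlorobenzoic anhydride | C/C=C(/C)C(=O)OC(=O)c1c(Cl)cc(Cl)cc1Cl | intermediate (not isolated)
17 | methyl 2-[(2R)-5-[(1R)-1-{[(2Z)-2-methylbut-2-enoyl]oxy}ethyl]-2,3-dihydro-1-benzofuran-2-yl]prop-2-enoate | C=C(C(=O)OC)[C@@H]1Oc2ccc([C@@H](C)OC(=O)/C(C)=C\C)cc2C1 | intermediate
18 | 2-[(2R)-5-[(1R)-1-{[(2Z)-2-methylbut-2-enoyl]oxy}ethyl]-2,3-dihydro-1-benzofuran-2-yl]prop-2-enoic acid (key-step precursor) | C=C(C(=O)O)[C@@H]1Oc2ccc([C@@H](C)OC(=O)/C(C)=C\C)cc2C1 | intermediate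
19 | (1R)-1-[(3aS,8bS)-3-methylidene-2-oxo-2,3,3a,8b-tetrahydrofuro[3,2-b][1]benzofuran-7-yl]ethyl (2Z)-2-methylbut-2-enoate (key-step product, cis-fused) | C=C1C(=O)O[C@H]2c3cc([C@@H](C)OC(=O)/C(C)=C\C)ccc3O[C@@H]12 | intermediate
20 | (1R)-1-[(2S,3S)-3-hydroxy-2-{3-[methoxy(methyl)amino]-3-oxoprop-1-en-2-yl}-2,3-dihydro-1-benzofuran-5-yl]ethyl (2Z)-2-methylbut-2-enoate | C=C(C(=O)N(C)OC)[C@@H]1Oc2ccc([C@@H](C)OC(=O)/C(C)=C\C)cc2[C@@H]1O | intermediate
21 | (1R)-1-[(2S,3S)-3-acetoxy-2-{3-[methoxy(methyl)amino]-3-oxoprop-1-en-2-yl}-2,3-dihydro-1-benzofuran-5-yl]ethyl (2Z)-2-methylbut-2-enoate | C=C(C(=O)N(C)OC)[C@@H]1Oc2ccc([C@@H](C)OC(=O)/C(C)=C\C)cc2[C@@H]1OC(C)=O | intermediate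
22 | (1R)-1-[(2S,3S)-3-acetoxy-2-(3-oxoprop-1-en-2-yl)-2,3-dihydro-1-benzofuran-5-yl]ethyl (2Z)-2-methylbut-2-enoate (CNP0294391.4) | C=C(C=O)[C@@H]1Oc2ccc([C@@H](C)OC(=O)/C(C)=C\C)cc2[C@@H]1OC(C)=O | target

**Count.** Total steps: 15. Longest linear sequence: 15 steps (1 to 22); methyl acrylate and angelic acid enter in single steps.

**Steps most likely to fail**

Step 12 (anodic lactonisation). Three processes could defeat it: deprotonation of the radical cation at the para side-chain carbon instead of C3; loss of the C2 proton from the C3 cation with aromatisation of ring B; and oxidation of the carboxylate itself with decarboxylation or oligomerisation of the acrylate. The fallback avoids C–H oxidation and brings the C3 oxygen in before ring B exists, using known reactions only. It sets out from carbonate 11 and comes back to the route at lactone 19. DABCO (cat.) and DBU should eliminate tert-butyl carbonate from 11 to give methyl (3E)-4-[5-acetyl-2-(triisopropylsilyloxy)phenyl]-2-methylidenebut-3-enoate F1. Shi epoxidation of its styrene-type double bond (D-fructose-derived ketone, KHSO5 as the triple salt 2KHSO5·KHSO4·K2SO4, K2CO3 buffer, 0 °C) should give methyl 2-[(2R,3R)-3-[5-acetyl-2-(triisopropylsilyloxy)phenyl]oxiran-2-yl]prop-2-enoate F2, the sense being that known for trans-β-methylstyrene. Camphorsulfonic acid in wet CH2Cl2 should let the ester carbonyl open the epoxide at the benzylic carbon with inversion and give (4R,5S)-5-[5-acetyl-2-(triisopropylsilyloxy)phenyl]-4-hydroxy-3-methylideneoxolan-2-one F3, with hydroxyl and aryl trans. Bu4NF/AcOH should free (4R,5S)-5-(5-acetyl-2-hydroxyphenyl)-4-hydroxy-3-methylideneoxolan-2-one F4. A Mitsunobu etherification (PPh3, DIAD, THF, 0 °C) displaces the C4 hydroxyl by the phenol with inversion, which can only close ring B cis, to give (3aS,8bS)-7-acetyl-3-methylidene-3a,8b-dihydrofuro[3,2-b][1]benzofuran-2(3H)-one F5. Corey–Bakshi–Shibata reduction ((S)-2-methyl-CBS-oxazaborolidine, catecholborane, −78 °C) should give (3aS,8bS)-7-[(1R)-1-hydroxyethyl]-3-methylidene-3a,8b-dihydrofuro[3,2-b][1]benzofuran-2(3H)-one F6, and angeloylation as in step 10 then gives 19.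

Step 8 (enantioconvergent etherification). Facial discrimination may be poor for an alkyl-substituted carbonate. The allylammonium ion may lose a benzylic proton and eliminate to a diene. The product ether may re-ionise and erode in enantiomeric purity. The fallback replaces nucleophilic amine catalysis by π-allylpalladium chemistry (a Tsuji–Trost etherification run as a dynamic kinetic asymmetric transformation, known for phenols and Morita–Baylis–Hillman carbonates). It sets out from 12 and comes back at 13. Zerovalent palladium from Pd2(dba)3·CHCl3 with the C2-symmetric diphosphine N,N'-bis[2-(diphenylphosphino)benzoyl]cyclohexane-1,2-diamine (the enantiomer that gives (2R)-13), in CH2Cl2 at rt, ionises the carbonate. The two diastereomeric allyl complexes interconvert by π–σ–π isomerisation, and the phenoxide closes ring B inside the chiral pocket. This detour makes no new compound (F0).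

Step 13 (lactone opening). The aluminium amide may also attack the angelate, the amine may add to the methylidene group in a conjugate sense, the hydroxy amide may close back to the lactone, or Lewis acid may trigger elimination across C2–C3. The fallback changes the order to reduce, protect, acetylate and reoxidise. It sets out from 19 and comes back at target 22.
- iBu2AlH (1.1 equiv, CH2Cl2, −78 °C) should reduce only the lactone, to (1R)-1-[(3aS,8bS)-2-hydroxy-3-methylidene-2,3,3a,8b-tetrahydrofuro[3,2-b][1]benzofuran-7-yl]ethyl (2Z)-2-methylbut-2-enoate F7.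
- NaBH4 with CeCl3·7H2O in MeOH at 0 °C reduces the open hydroxy-enal form 1,2 to (1R)-1-[(2S,3S)-3-hydroxy-2-(3-hydroxyprop-1-en-2-yl)-2,3-dihydro-1-benzofuran-5-yl]ethyl (2Z)-2-methylbut-2-enoate F8.
- tBuMe2SiCl and imidazole at 0 °C silylate the primary allylic alcohol to give (1R)-1-[(2S,3S)-2-[3-(tert-butyldimethylsilyloxy)prop-1-en-2-yl]-3-hydroxy-2,3-dihydro-1-benzofuran-5-yl]ethyl (2Z)-2-methylbut-2-enoate F9.
- Ac2O, pyridine and DMAP (cat.) give (1R)-1-[(2S,3S)-3-acetoxy-2-[3-(tert-butyldimethylsilyloxy)prop-1-en-2-yl]-2,3-dihydro-1-benzofuran-5-yl]ethyl (2Z)-2-methylbut-2-enoate F10.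
- HF·pyridine in THF gives (1R)-1-[(2S,3S)-3-acetoxy-2-(3-hydroxyprop-1-en-2-yl)-2,3-dihydro-1-benzofuran-5-yl]ethyl (2Z)-2-methylbut-2-enoate F11.
- MnO2 in CH2Cl2 oxidises the allylic alcohol to 22.

**Further compounds**

F1 | step 12 | methyl (3E)-4-[5-acetyl-2-(triisopropylsilyloxy)phenyl]-2-methylidenebut-3-enoate | C=C(C(=O)OC)/C=C/c1cc(C(C)=O)ccc1O[Si](C(C)C)(C(C)C)C(C)C
F2 | step 12 | methyl 2-[(2R,3R)-3-[5-acetyl-2-(triisopropylsilyloxy)phenyl]oxiran-2-yl]prop-2-enoate | C=C(C(=O)OC)[C@H]1O[C@@H]1c2cc(C(C)=O)ccc2O[Si](C(C)C)(C(C)C)C(C)C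
F3 | step 12 | (4R,5S)-5-[5-acetyl-2-(triisopropylsilyloxy)phenyl]-4-hydroxy-3-methylideneoxolan-2-one | C=C1C(=O)O[C@@H](c2cc(C(C)=O)ccc2O[Si](C(C)C)(C(C)C)C(C)C)[C@@H]1O
F4 | step 12 | (4R,5S)-5-(5-acetyl-2-hydroxyphenyl)-4-hydroxy-3-methylideneoxolan-2-one | C=C1C(=O)O[C@@H](c2cc(C(C)=O)ccc2O)[C@@H]1O
F5 | step 12 | (3aS,8bS)-7-acetyl-3-methylidene-3a,8b-dihydrofuro[3,2-b][1]benzofuran-2(3H)-one | C=C1C(=O)O[C@H]2c3cc(C(C)=O)ccc3O[C@@H]12
F6 | step 12 | (3aS,8bS)-7-[(1R)-1-hydroxyethyl]-3-methylidene-3a,8b-dihydrofuro[3,2-b][1]benzofuran-2(3H)-one | C=C1C(=O)O[C@H]2c3cc([C@@H](C)O)ccc3O[C@@H]12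
F0 | step 8 | none | none
F7 | step 13 | (1R)-1-[(3aS,8bS)-2-hydroxy-3-methylidene-2,3,3a,8b-tetrahydrofuro[3,2-b][1]benzofuran-7-yl]ethyl (2Z)-2-methylbut-2-enoate (lactol, both anomers) | C=C1C(O)O[C@H]2c3cc([C@@H](C)OC(=O)/C(C)=C\C)ccc3O[C@@H]12
F8 | step 13 | (1R)-1-[(2S,3S)-3-hydroxy-2-(3-hydroxyprop-1-en-2-yl)-2,3-dihydro-1-benzofuran-5-yl]ethyl (2Z)-2-methylbut-2-enoate | C=C(CO)[C@@H]1Oc2ccc([C@@H](C)OC(=O)/C(C)=C\C)cc2[C@@H]1O
F9 | step 13 | (1R)-1-[(2S,3S)-2-[3-(tert-butyldimethylsilyloxy)prop-1-en-2-yl]-3-hydroxy-2,3-dihydro-1-benzofuran-5-yl]ethyl (2Z)-2-methylbut-2-enoate | C=C(CO[Si](C)(C)C(C)(C)C)[C@@H]1Oc2ccc([C@@H](C)OC(=O)/C(C)=C\C)cc2[C@@H]1O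
F10 | step 13 | (1R)-1-[(2S,3S)-3-acetoxy-2-[3-(tert-butyldimethylsilyloxy)prop-1-en-2-yl]-2,3-dihydro-1-benzofuran-5-yl]ethyl (2Z)-2-methylbut-2-enoate | C=C(CO[Si](C)(C)C(C)(C)C)[C@@H]1Oc2ccc([C@@H](C)OC(=O)/C(C)=C\C)cc2[C@@H]1OC(C)=O
F11 | step 13 | (1R)-1-[(2S,3S)-3-acetoxy-2-(3-hydroxyprop-1-en-2-yl)-2,3-dihydro-1-benzofuran-5-yl]ethyl (2Z)-2-methylbut-2-enoate | C=C(CO)[C@@H]1Oc2ccc([C@@H](C)OC(=O)/C(C)=C\C)cc2[C@@H]1OC(C)=O
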